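The south-east run left a leftover: at 5.00 h it still read 3.5 % of first end groups, although second end groups were charged in excess, 0.018 M against 0.013 M. So second end groups also go another way. From the balance at that reading, the lost fraction of their charge was

0.335

| setting | south-east | north | amber | ochre |
|---|---|---|---|---|
| first end groups | 0.013 M | 0.010 M | 0.020 M | 0.020 M |
| second end groups | 0.018 M | 0.018 M | 0.0180 M | 0.0360 M |
| remark | run made earlier | run made earlier |  |  |
| time |  |  | 15 h | 15 h |

| run | time / h | side product / % | rings / % | first end groups / % | links / % |
|---|---|---|---|---|---|
| south-east | 0.833 | 1.6 | 52.3 | 13.8 | 31.1 |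
| south-east | 1.50 | 3.5 | 60.7 | 6.9 | 30.8 |
| south-east | 2.50 | 3.4 | 60.4 | 5.3 | 32.2 |
| south-east | 3.00 | 3.9 | 59.0 | 5.1 | 29.2 |
| south-east | 4.00 | 4.8 | 59.7 | 6.1 | 29.1 |
| south-east | 5.00 | 3.8 | 59.8 | 3.5 | 30.4 |
| north | 0.250 | 0 | 29.7 | 44.2 | 24.9 |
| north | 0.833 | 0.8 | 50.1 | 11.7 | 35.6 |
| north | 1.33 | 3.9 | 58.5 | 6.3 | 36.5 |
| north | 2.50 | 2.5 | 60.8 | 0.7 | 36.6 |
| north | 3.00 | 1.7 | 62.7 | 0 | 36.1 |
| north | 4.00 | 3.1 | 63.0 | 0.6 | 34.3 |
| north | 5.00 | 1.0 | 62.6 | 0 | 34.8 |

(each reading ± 1 percentage point)

- percent here means first end groups units held: one side product counts as two
- what may be going on: first end groups + second end groups -> links; first end groups + second end groups -> rings; links -> over-reaction product; first end groups + links -> side product; second end groups -> decomposed reagent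

- which of these there is most of at the end, counted by the first end groups in it, amber (links / rings / side product / first end groups)
- which of these there is most of at the end, counted by the first end groups in it, ochre (links / rings / side product / first end groups)
- amount of the one of these that there is most of at the end, in percent of the first end groups charged, amber
- amount of the one of these that there is most of at the end, in percent of the first end groups charged, ochre

In the north run, links per ring read 0.838 up to 0.250 h, then 0.525 for what formed up to 0.833 h. Two steps of equal order in second end groups keep that ratio level, so I took links as first order in them and rings as order zero, pseudo-first-order in first end groups. Links per ring (the selectivity) then equals second end groups over the crossing level, the concentration at which both form equally fast. I read it from north's first interval: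

mean second end groups = 0.0152 M
crossing level = 0.0181 M

That is 1.01 of amber's charge and 0.504 of ochre's.

I built the flask up in turn. With the main steps alone and second end groups held at charge, ochre's ring share is 33.5 %. Letting first end groups use them, with the mean level lowered by half their charge, it becomes 41.1 %.

Next came the loss. As a rough guess I carried south-east's lost fraction over unchanged. On that guess ochre keeps 0.0239 M of second end groups, more than the 0.020 M of first end groups, so I expected first end groups to be consumed in ochre and links to lead at that ring share. On the same guess amber converts 59.9 % at a ring share of 66.8 %, giving rings 40.0 %. That is more than the 19.9 % of links the same reckoning gives for amber, so I named rings for amber, leaving side product unreckoned.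

The forecast named rings for amber at 36 % (30 % to 44 %) and rings for ochre at 50 % (42 % to 58 %): “Links/rings ≈ 120 M⁻¹ × [first end groups], so links need high concentration.” My reckoning differs, naming links in ochre.

Amber ended with rings at 47.2 %, ochre with links at 52.2 %, rings there 43.1 %. South-east's lost fraction, 33.5 %, did not carry over: decomposed reagent took 45.7 % of ochre's second end groups and 19.7 % of amber's.

    first end groups + second end groups → links (k = 116 M⁻¹ h⁻¹)
    first end groups + second end groups → rings, rate k2*[first end groups] as long as [second end groups] is above zero (k = 1.65 h⁻¹)
    links → over-reaction product (k = 2.55 × 10⁻⁴ h⁻¹)
    first end groups + links → side product (k = 12.4 M⁻¹ h⁻¹)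
    second end groups → decomposed reagent (k = 1.11 h⁻¹)

Ochre's charge stood at twice my crossing level, amber's at 0.992 of it. In amber, rings used second end groups at 0.79 of the link rate at the start and 2.1 of it by 0.192 h.

In a neighbour flask, amber with 0.0080 M of first end groups, the crossing level gives a ring share of 56.4 %. That flask ended with rings at 60.1 % and links at 38.0 %.

Readings and results were generated by integration for substances that don't exist; the scatter is artificial.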